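**Retrosynthetic overview** (target = pyrrhoxanthin, 3S,5R,6S,3'R, all-E except the Z-ylidene)
1. The C8–C9 bond is cut last (Stille): a West epoxy-vinylstannane plus an α-bromo-γ-ylidenebutenolide that already carries the whole East polyenyne.
2. The butenolide is the last ring formed: the C19 carboxyl oxygen closes onto C11 (5-exo-dig) in the same flask in which C10–C11 is made from (E)-2,3-dibromoacrylic acid and the C25 polyenyne alkyne.
3. The polyenyne comes from a Wittig union of a C15 acetylenic phosphonium salt and a C8 dienynal, both built from (E)-3-methylpent-2-en-4-yn-1-ol.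
4. The epoxide is the first ring formed: oxidation of the 5,6-double bond of the preformed ring, with oxygen put anti to the C3 oxygen through a bromonium/hydroxide/ring-closure sequence, because direct peracid transfer favours the syn face.
5. Both six-membered rings come from one (R)-enol triflate made from (−)-actinol; they are bought, not built.

Assumption: (−)-actinol, (E)-3-methylpent-2-en-4-yn-1-ol and (triphenylphosphoranylidene)acetaldehyde are taken as purchasable; position labels (C3, C5, C6, C9–C11, C19) follow carotenoid numbering of the target.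

**Step 1**
Reactants: 1 (4R,6R)-4-hydroxy-2,2,6-trimethylcyclohexanone
Product: 2 (1R,5R)-3,3,5-trimethyl-4-oxocyclohexyl acetate
Conditions: Ac2O, pyridine, DMAP (cat.), CH2Cl2, 0 °C to rt
Reagents that add atoms: acetic anhydride, CC(=O)OC(C)=O
Why: DMAP-catalysed acylation of the secondary alcohol; the ketone is inert and both stereocentres are untouched.

**Step 2**
Reactants: 2 (1R,5R)-3,3,5-trimethyl-4-oxocyclohexyl acetate
Product: 3 (1R)-3,5,5-trimethyl-4-{[(trifluoromethyl)sulfonyl]oxy}cyclohex-3-en-1-yl acetate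
Conditions: Tf2O, 2,6-di-tert-butyl-4-methylpyridine, CH2Cl2, 0 °C to rt
Reagents that add atoms: trifluoromethanesulfonic anhydride, O=S(=O)(OS(=O)(=O)C(F)(F)F)C(F)(F)F
Why: Stang-type enol triflate formation under non-enolate conditions (acetate tolerated); the ketone has only one α-hydrogen, so a single tetrasubstituted triflate forms, the methyl-bearing centre is erased on purpose and the acetoxy centre is kept.

**Step 3**
Reactants: 3 (1R)-3,5,5-trimethyl-4-{[(trifluoromethyl)sulfonyl]oxy}cyclohex-3-en-1-yl acetate; 4 (E)-3-methylpent-2-en-4-yn-1-ol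
Product: 5 (1R)-4-[(3E)-5-hydroxy-3-methylpent-3-en-1-yn-1-yl]-3,5,5-trimethylcyclohex-3-en-1-yl acetate
Conditions: Pd(PPh3)4 (5 mol%), CuI (10 mol%), Et3N, DMF, 50 °C, degassed
Reagents that add atoms: none
Why: Sonogashira coupling of the enol triflate with the terminal alkyne; the E-enyne geometry, the free primary alcohol and the acetoxy stereocentre are carried through unchanged.

**Step 4**
Reactants: 5 (1R)-4-[(3E)-5-hydroxy-3-methylpent-3-en-1-yn-1-yl]-3,5,5-trimethylcyclohex-3-en-1-yl acetate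
Product: 6 {(2E)-5-[(4R)-4-acetoxy-2,6,6-trimethylcyclohex-1-en-1-yl]-3-methylpent-2-en-4-yn-1-yl}triphenylphosphonium bromide
Conditions: PPh3·HBr, CH2Cl2, rt
Reagents that add atoms: triphenylphosphine hydrobromide, [Br-].[PH+](c1ccccc1)(c1ccccc1)c1ccccc1
Why: acid-mediated substitution of the allylic alcohol by triphenylphosphine (classical carotenoid phosphonium salt formation); the conjugated primary salt is the thermodynamic product and the trisubstituted double bond stays E.

**Step 5**
Reactants: 4 (E)-3-methylpent-2-en-4-yn-1-ol; 7 (triphenylphosphoranylidene)acetaldehyde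
Product: 9 (2E,4E)-5-methylhepta-2,4-dien-6-ynal, via enynal 8 (not isolated)
Conditions: MnO2 (activated, excess), CH2Cl2, rt; filter; then 7 (1.0 equiv), toluene, 70 °C
Reagents that add atoms: none
Why: allylic oxidation with MnO2, then Wittig reaction of the stabilised formyl ylide gives the E-enal; the volatile enynal is used as its filtered solution and one equivalent of ylide limits a second homologation.

**Step 6**
Reactants: 6 {(2E)-5-[(4R)-4-acetoxy-2,6,6-trimethylcyclohex-1-en-1-yl]-3-methylpent-2-en-4-yn-1-yl}triphenylphosphonium bromide; 9 (2E,4E)-5-methylhepta-2,4-dien-6-ynal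
Product: 10 (1R)-4-[(3E,5E,7E,9E)-3,10-dimethyldodeca-3,5,7,9-tetraene-1,11-diyn-1-yl]-3,5,5-trimethylcyclohex-3-en-1-yl acetate
Conditions: 1,2-epoxybutane, EtOH, 70 °C, dark; then heptane, reflux (Z to E at the new CH=CH); crystallise
Reagents that add atoms: none
Why: Wittig olefination under neutral, epoxide-buffered conditions that spare the acetate and the terminal alkyne; the new unhindered CH=CH forms as an E/Z mixture that is equilibrated to E by heating, and no stereocentre is made.

**Step 7**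
Reactants: 11 propiolic acid
Product: 12 (E)-2,3-dibromoprop-2-enoic acid
Conditions: Br2, CHCl3, 0 °C to rt, dark
Reagents that add atoms: bromine, BrBr
Why: electrophilic anti-addition of bromine to the alkyne gives the E-dibromide, which places the β-bromine cis to the carboxyl as the later ring closure requires.

**Step 8** (key ring-forming step: butenolide)
Reactants: 10 (1R)-4-[(3E,5E,7E,9E)-3,10-dimethyldodeca-3,5,7,9-tetraene-1,11-diyn-1-yl]-3,5,5-trimethylcyclohex-3-en-1-yl acetate; 12 (E)-2,3-dibromoprop-2-enoic acid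
Product: 14 (1R)-4-[(3E,5E,7E,9E,11Z)-11-(4-bromo-5-oxofuran-2(5H)-ylidene)-3,10-dimethylundeca-3,5,7,9-tetraen-1-yn-1-yl]-3,5,5-trimethylcyclohex-3-en-1-yl acetate, via enynoic acid 13 (not isolated)
Conditions: PdCl2(PPh3)2 (5 mol%), CuI (10 mol%), Et3N (3 equiv), MeCN, rt, degassed, dark
Reagents that add atoms: none
Why: tandem Sonogashira coupling and 5-exo-dig lactonisation (Lu–Negishi–Rossi type): coupling at the more reactive β-C–Br leaves the carboxyl cis to the new alkyne, and the carboxylate then adds anti across the metal-activated triple bond, so the C19 oxygen closes onto C11 and the Z-ylidene geometry is set directly, while the α-bromine survives as the handle for the West end.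

**Step 9**
Reactants: 3 (1R)-3,5,5-trimethyl-4-{[(trifluoromethyl)sulfonyl]oxy}cyclohex-3-en-1-yl acetate; 15 ethynyltrimethylsilane
Product: 16 (1R)-3,5,5-trimethyl-4-[(trimethylsilyl)ethynyl]cyclohex-3-en-1-yl acetate
Conditions: PdCl2(PPh3)2 (5 mol%), CuI (10 mol%), Et3N, DMF, 50 °C
Reagents that add atoms: none
Why: Sonogashira coupling of the same enol triflate; the silyl group protects the alkyne terminus during the next step and the stereocentre is untouched.

**Step 10** (key ring-forming step: epoxide)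
Reactants: 16 (1R)-3,5,5-trimethyl-4-[(trimethylsilyl)ethynyl]cyclohex-3-en-1-yl acetate
Product: 20 (1R,3S,6R)-6-ethynyl-1,5,5-trimethyl-7-oxabicyclo[4.1.0]heptan-3-ol, via bromohydrin 17 (not isolated), via silylated epoxy acetate 18 (not isolated), via epoxy alkyne acetate 19 (not isolated)
Conditions: NBS, THF/H2O (4:1), 0 °C, dark; then K2CO3, MeOH, 0 °C to rt
Reagents that add atoms: water, O; N-bromosuccinimide, O=C1CCC(=O)N1Br (its bromine is held only in 17 and is lost again)
Why: halohydrin route to the epoxide on the preformed ring: the bromonium ion forms on the less hindered face (anti to the pseudo-axial C1 methyl, syn to the equatorial C3 acetate), water opens it trans-diaxially at C5 (Markovnikov, away from the alkynyl-bearing C6), and carbonate closes the C5 alkoxide onto C6 with inversion (Fürst–Plattner control, as in the β-epoxides of 5,6-unsaturated steroids), so the epoxide oxygen ends anti to the C3 oxygen (5R,6R relative to 3S); the same carbonate/methanol removes the silyl group and the acetate.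

**Step 11**
Reactants: 20 (1R,3S,6R)-6-ethynyl-1,5,5-trimethyl-7-oxabicyclo[4.1.0]heptan-3-ol
Product: 21 (1R,3S,6S)-1,5,5-trimethyl-6-[(E)-2-(tributylstannyl)ethenyl]-7-oxabicyclo[4.1.0]heptan-3-ol
Conditions: Bu3SnH, PdCl2(PPh3)2 (2 mol%), THF, 0 °C
Reagents that add atoms: tributyltin hydride, CCCC[SnH](CCCC)CCCC
Why: palladium-catalysed syn-hydrostannation of the terminal alkyne; tin goes to the terminal carbon, away from the quaternary epoxide carbon, which gives the E-vinylstannane and leaves the three stereocentres untouched.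

**Step 12**
Reactants: 14 (1R)-4-[(3E,5E,7E,9E,11Z)-11-(4-bromo-5-oxofuran-2(5H)-ylidene)-3,10-dimethylundeca-3,5,7,9-tetraen-1-yn-1-yl]-3,5,5-trimethylcyclohex-3-en-1-yl acetate; 21 (1R,3S,6S)-1,5,5-trimethyl-6-[(E)-2-(tributylstannyl)ethenyl]-7-oxabicyclo[4.1.0]heptan-3-ol
Product: 22 pyrrhoxanthin, the target (3S,5R,6S,3'R)
Conditions: Pd2(dba)3 (2.5 mol%), AsPh3 (20 mol%), NMP, 40 °C, degassed, dark
Reagents that add atoms: none
Why: Stille coupling of the α-bromobutenolide with the vinylstannane under base-free conditions, with retention of both alkene geometries; the free hydroxyl, the epoxide, the acetate and the polyene are tolerated and no stereocentre is touched.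

**Compound list**
1 | (4R,6R)-4-hydroxy-2,2,6-trimethylcyclohexanone, (−)-actinol | O[C@H]1CC(C)(C)C(=O)[C@H](C)C1 | starting material
2 | (1R,5R)-3,3,5-trimethyl-4-oxocyclohexyl acetate | CC(=O)O[C@H]1CC(C)(C)C(=O)[C@H](C)C1 | intermediate
3 | (1R)-3,5,5-trimethyl-4-{[(trifluoromethyl)sulfonyl]oxy}cyclohex-3-en-1-yl acetate | CC(=O)O[C@@H]1CC(C)=C(OS(=O)(=O)C(F)(F)F)C(C)(C)C1 | intermediate
4 | (E)-3-methylpent-2-en-4-yn-1-ol | C#C/C(C)=C/CO | starting material
5 | (1R)-4-[(3E)-5-hydroxy-3-methylpent-3-en-1-yn-1-yl]-3,5,5-trimethylcyclohex-3-en-1-yl acetate | CC(=O)O[C@@H]1CC(C)=C(C#C/C(C)=C/CO)C(C)(C)C1 | intermediate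
6 | {(2E)-5-[(4R)-4-acetoxy-2,6,6-trimethylcyclohex-1-en-1-yl]-3-methylpent-2-en-4-yn-1-yl}triphenylphosphonium bromide | CC(=O)O[C@@H]1CC(C)=C(C#C/C(C)=C/C[P+](c2ccccc2)(c2ccccc2)c2ccccc2)C(C)(C)C1.[Br-] | intermediate
7 | (triphenylphosphoranylidene)acetaldehyde | O=CC=P(c1ccccc1)(c1ccccc1)c1ccccc1 | starting material
8 | (E)-3-methylpent-2-en-4-ynal (not isolated) | C#C/C(C)=C/C=O | intermediate
9 | (2E,4E)-5-methylhepta-2,4-dien-6-ynal | C#C/C(C)=C/C=C/C=O | intermediate
10 | (1R)-4-[(3E,5E,7E,9E)-3,10-dimethyldodeca-3,5,7,9-tetraene-1,11-diyn-1-yl]-3,5,5-trimethylcyclohex-3-en-1-yl acetate | CC(=O)O[C@@H]1CC(C)=C(C#C/C(C)=C/C=C/C=C/C=C(C)/C#C)C(C)(C)C1 | intermediate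
11 | propiolic acid | C#CC(=O)O | starting material
12 | (E)-2,3-dibromoprop-2-enoic acid (β-Br cis to CO2H) | OC(=O)/C(Br)=C\Br | intermediate
13 | (2E,6E,8E,10E,12E)-15-[(4R)-4-acetoxy-2,6,6-trimethylcyclohex-1-en-1-yl]-2-bromo-6,13-dimethylpentadeca-2,6,8,10,12-pentaene-4,14-diynoic acid, CO2H cis to the alkynyl group (not isolated) | CC(=O)O[C@@H]1CC(C)=C(C#C/C(C)=C/C=C/C=C/C=C(C)/C#C/C=C(/Br)C(=O)O)C(C)(C)C1 | intermediate
14 | (1R)-4-[(3E,5E,7E,9E,11Z)-11-(4-bromo-5-oxofuran-2(5H)-ylidene)-3,10-dimethylundeca-3,5,7,9-tetraen-1-yn-1-yl]-3,5,5-trimethylcyclohex-3-en-1-yl acetate | CC(=O)O[C@@H]1CC(C)=C(C#C/C(C)=C/C=C/C=C/C=C(C)/C=C2C=C(Br)C(=O)O/2)C(C)(C)C1 | intermediate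
15 | ethynyltrimethylsilane | C#C[Si](C)(C)C | starting material
16 | (1R)-3,5,5-trimethyl-4-[(trimethylsilyl)ethynyl]cyclohex-3-en-1-yl acetate | CC(=O)O[C@@H]1CC(C)=C(C#C[Si](C)(C)C)C(C)(C)C1 | intermediate
17 | (1S,3R,4S)-4-bromo-3-hydroxy-3,5,5-trimethyl-4-[(trimethylsilyl)ethynyl]cyclohexyl acetate, trans-diaxial bromohydrin with OH anti to OAc (not isolated) | CC(=O)O[C@@H]1C[C@@](C)(O)[C@@](Br)(C#C[Si](C)(C)C)C(C)(C)C1 | intermediate
18 | (1R,3S,6R)-1,5,5-trimethyl-6-[(trimethylsilyl)ethynyl]-7-oxabicyclo[4.1.0]heptan-3-yl acetate (not isolated) | C[Si](C)(C)C#C[C@@]12O[C@]1(C)C[C@@H](OC(C)=O)CC2(C)C | intermediate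
19 | (1R,3S,6R)-6-ethynyl-1,5,5-trimethyl-7-oxabicyclo[4.1.0]heptan-3-yl acetate (not isolated) | C#C[C@@]12O[C@]1(C)C[C@@H](OC(C)=O)CC2(C)C | intermediate
20 | (1R,3S,6R)-6-ethynyl-1,5,5-trimethyl-7-oxabicyclo[4.1.0]heptan-3-ol, epoxide O anti to OH | C#C[C@@]12O[C@]1(C)C[C@@H](O)CC2(C)C | intermediate
21 | (1R,3S,6S)-1,5,5-trimethyl-6-[(E)-2-(tributylstannyl)ethenyl]-7-oxabicyclo[4.1.0]heptan-3-ol | CCCC[Sn](CCCC)(CCCC)/C=C/[C@@]12O[C@]1(C)C[C@@H](O)CC2(C)C | intermediate
22 | pyrrhoxanthin (3S,5R,6S,3'R) | CC(=O)O[C@@H]1CC(C)=C(C#C/C(C)=C/C=C/C=C/C=C(C)/C=C2C=C(/C=C/[C@@]34O[C@]3(C)C[C@@H](O)CC4(C)C)C(=O)O/2)C(C)(C)C1 | target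

**Totals**
Total step count: 12. Longest linear sequence: 7 steps (1, 2, 3, 4, 6, 8, 12; from 1 to 22).

**Three steps most likely to fail**

Step 10 (epoxide face and chemoselectivity). The bromonium ion may open with poor face control, or water may add through the alkyne in a conjugate sense. The fallback sets out from 3 and replaces substrate control by reagent control. Stille hydroxymethylation of 3 with (tributylstannyl)methanol (Pd(PPh3)4, LiCl, dioxane, 100 °C) gives (1R)-4-(hydroxymethyl)-3,5,5-trimethylcyclohex-3-en-1-yl acetate F1. Sharpless asymmetric epoxidation (Ti(OiPr)4, D-(−)-diethyl tartrate, t-BuOOH, 4 Å molecular sieves, CH2Cl2, −20 °C) delivers oxygen anti to the acetoxy group and gives (1R,3S,6R)-6-(hydroxymethyl)-1,5,5-trimethyl-7-oxabicyclo[4.1.0]heptan-3-yl acetate F2. Dess–Martin oxidation (NaHCO3, CH2Cl2) gives (1R,3S,6S)-6-formyl-1,5,5-trimethyl-7-oxabicyclo[4.1.0]heptan-3-yl acetate F3. Ohira–Bestmann homologation (dimethyl (1-diazo-2-oxopropyl)phosphonate, K2CO3, MeOH) makes the alkyne and removes the acetate in the same flask, so the route is rejoined at 20.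

Step 8 (tandem coupling and lactonisation on the full polyenyne). Risks are 6-endo closure to a pyranone, a second coupling at the α-bromine, alkyne homocoupling and polyene isomerisation. The fallback sets out from 9 and forms the ring on this small, robust alkyne before the polyene is completed. Compound 9 and 12 under the same PdCl2(PPh3)2/CuI/Et3N conditions give (2E,4E,6Z)-6-(4-bromo-5-oxofuran-2(5H)-ylidene)-5-methylhexa-2,4-dienal F4. Wittig reaction of this aldehyde with phosphonium salt 6 (1,2-epoxybutane, EtOH, 70 °C, then thermal Z to E equilibration) closes the polyene and comes back to the route at 14.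

Step 11 (hydrostannation next to an alkynyl epoxide). Zerovalent palladium can open the propargylic epoxide to an allene, and the regiochemistry of tin addition may be incomplete. The fallback sets out from 20 and changes the metal and the final coupling. Hydroboration with pinacolborane (2.2 equiv, Cp2ZrHCl 10 mol%, Et3N, CH2Cl2, 40 °C) gives (1R,3S,6S)-1,5,5-trimethyl-6-[(E)-2-(4,4,5,5-tetramethyl-1,3,2-dioxaborolan-2-yl)ethenyl]-7-oxabicyclo[4.1.0]heptan-3-ol F5. Suzuki–Miyaura coupling of this boronate with 14 (Pd(PPh3)4, Tl2CO3, THF/H2O, rt) then comes back to the route directly at 22, bypassing the tin compound 21.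

**Further compounds**
F1 | step 10 | (1R)-4-(hydroxymethyl)-3,5,5-trimethylcyclohex-3-en-1-yl acetate | CC(=O)O[C@@H]1CC(C)=C(CO)C(C)(C)C1
F2 | step 10 | (1R,3S,6R)-6-(hydroxymethyl)-1,5,5-trimethyl-7-oxabicyclo[4.1.0]heptan-3-yl acetate | OC[C@@]12O[C@]1(C)C[C@@H](OC(C)=O)CC2(C)C
F3 | step 10 | (1R,3S,6S)-6-formyl-1,5,5-trimethyl-7-oxabicyclo[4.1.0]heptan-3-yl acetate | O=C[C@@]12O[C@]1(C)C[C@@H](OC(C)=O)CC2(C)C
F4 | step 8 | (2E,4E,6Z)-6-(4-bromo-5-oxofuran-2(5H)-ylidene)-5-methylhexa-2,4-dienal | O=C/C=C/C=C(C)/C=C1C=C(Br)C(=O)O/1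
F5 | step 11 | (1R,3S,6S)-1,5,5-trimethyl-6-[(E)-2-(4,4,5,5-tetramethyl-1,3,2-dioxaborolan-2-yl)ethenyl]-7-oxabicyclo[4.1.0]heptan-3-ol | CC1(C)OB(/C=C/[C@@]23O[C@]2(C)C[C@@H](O)CC3(C)C)OC1(C)C
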